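**Plan**

- Retrosynthesis: the side-chain enone is traced back to the trisubstituted alkene of a homoprenyl chain (1,3-oxygen transposition). The palmitate ester and the C8 formyl group are traced back to a phthalide spanning C7/C8. Both bonds from the arene to the pyran ring, C4–C4a and O1–C8a, are then cut together.
- Forward: the benzene ring is bought and dressed as 7-iodo-5-methoxyphthalide. The pyran ring is closed onto it in one palladium/norbornene annulation with a 1,3-bromohydrin made from (R)-linalool. The side chain is then oxidised, and last the lactone is opened, acylated and oxidised.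
- Enabling feature: the C8a–I carbon is flanked by the lactone carbonyl carbon on C8 (ortho blocking group, later the formyl carbon) and by the only free ortho C4a–H. C4–C3–C2–O1 is a bromohydrin whose tertiary alkoxide has no hydrogen on the carbinol carbon.
- Stereochemistry: the single stereocentre C2 is the carbinol carbon of (R)-(−)-linalool; no bond to it is made or broken.

Key step: step 5

Remark: chroman numbering (O1, C2–C4, C4a, C5–C8, C8a) is used for all tricyclic intermediates. Commercial (R)-(−)-linalool is taken as enantiomerically pure. The C2 descriptor changes between R and S along the route only through CIP ranking; the geometry does not change.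

**Route**

Step 1
Reactants: 1 4-methoxy-2-methylbenzoic acid
Product: 2 2-iodo-4-methoxy-6-methylbenzoic acid
Conditions: Pd(OAc)2 (5 mol %), PhI(OAc)2, I2, DMF, 100 °C, dark
Reagents that add atoms: iodine, II (delivered as acetyl hypoiodite formed in the flask)
Why: Carboxylate-directed ortho C–H iodination under divalent palladium catalysis (cyclopalladation at C6, the only ortho C–H of the acid, then oxidation by IOAc and C–I reductive elimination) should place iodine next to the carboxyl, the uncatalysed iodination ortho to the methoxy group being slow in DMF on this carboxyl-deactivated ring.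

Step 2
Reactants: 2 2-iodo-4-methoxy-6-methylbenzoic acid
Product: 4 7-iodo-5-methoxyisobenzofuran-1(3H)-one (7-iodo-5-methoxyphthalide), via 2-(bromomethyl)-6-iodo-4-methoxybenzoic acid 3 (not isolated)
Conditions: NBS (1.05 equiv), AIBN (cat.), PhCl, 85 °C; then NaHCO3, H2O/THF, 50 °C
Reagents that add atoms: none
Why: Wohl–Ziegler benzylic bromination of the only benzylic methyl, followed by intramolecular O-alkylation of the carboxylate (5-exo-tet), should give the phthalide that ties the future C7 and C8 carbons into one temporary ring.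

Step 3
Reactants: 5 (R)-(−)-linalool [(3R)-3,7-dimethylocta-1,6-dien-3-ol]
Product: 7 (3R)-3,7-dimethyloct-6-ene-1,3-diol, via B-alkyl-9-BBN adduct 6 (not isolated)
Conditions: 9-BBN (1.3 equiv), THF, 0 °C to rt; then NaOH, H2O2, H2O, 0 °C to rt
Reagents that add atoms: hydrogen peroxide, OO
Why: Brown hydroboration–oxidation with the bulky 9-BBN should add anti-Markovnikov to the monosubstituted vinyl group only and leave the trisubstituted alkene and the stereocentre untouched.

Step 4
Reactants: 7 (3R)-3,7-dimethyloct-6-ene-1,3-diol
Product: 8 (3R)-1-bromo-3,7-dimethyloct-6-en-3-ol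
Conditions: CBr4, PPh3, CH2Cl2, 0 °C
Reagents that add atoms: carbon tetrabromide, BrC(Br)(Br)Br
Why: In the Appel reaction only the unhindered primary hydroxyl forms the alkoxyphosphonium ion that bromide displaces by SN2; the tertiary carbinol is not involved, so its configuration is kept.

Step 5
Reactants: 4 7-iodo-5-methoxyphthalide; 8 (3R)-1-bromo-3,7-dimethyloct-6-en-3-ol (1.5 equiv)
Product: 9 (2R)-5-methoxy-2-methyl-2-(4-methylpent-3-en-1-yl)-3,4-dihydro-2H-furo[3,4-h]chromen-9(7H)-one
Conditions: Pd(OAc)2 (10 mol %), XPhos (20 mol %), norbornene (2 equiv), Cs2CO3 (3 equiv), 1,4-dioxane, 100 °C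
Reagents that add atoms: none
Why: Proposed new method: zerovalent palladium inserts into the C8a–I bond of 4; norbornene carbopalladation and carbonate-assisted palladation of the only free ortho C–H (C4a–H, the other ortho position being the lactone-bearing C8) give the aryl–norbornyl palladacycle, which takes up the primary C–Br bond of 8 (tetravalent palladium), forms C4–C4a by reductive elimination and expels norbornene by β-carbon elimination because the arene is now doubly ortho-substituted. The aryl palladium species left behind is chelated by the tertiary alkoxide and closes the pyran ring by C(sp2)–O reductive elimination from a seven-membered oxapalladacycle (ipso substitution at C8a giving the six-membered ring), which returns zerovalent palladium. The closest known reaction types are the palladium/norbornene (Catellani) annulations of aryl iodides with epoxides to 2,3-dihydrobenzofurans and with bromoalkylamines to indolines and tetrahydroquinolines, together with the palladium-catalysed intramolecular etherification of aryl halides by tertiary alcohols; the one-pot ortho-alkylation/ipso-etherification with a 3-bromo tertiary alcohol to a chroman is the untested extension. No stereocentre is created: C2 comes from (R)-linalool and none of its four bonds is touched, so its configuration is retained. The step needs alkylation before ipso termination and C–O closure in preference to Heck or β-hydride pathways; the blocked C8 enforces mono-alkylation at C4a, the alkoxide has no hydrogen on its carbinol carbon, and the trisubstituted alkene is too hindered to insert.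

Step 6
Reactants: 9 (2R)-chroman lactone with the 4-methylpent-3-enyl chain
Product: 10 (2S)-2-[2-(3,3-dimethyloxiran-2-yl)ethyl]-5-methoxy-2-methyl-3,4-dihydro-2H-furo[3,4-h]chromen-9(7H)-one (both epimers at the oxirane CH)
Conditions: mCPBA (1.1 equiv), NaHCO3, CH2Cl2, 0 °C
Reagents that add atoms: 3-chloroperoxybenzoic acid, OOC(=O)c1cccc(Cl)c1
Why: Prilezhaev epoxidation should take the only alkene, an electron-rich trisubstituted one; the new oxirane centre forms without control and is erased in step 7.

Step 7
Reactants: 10 epoxide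
Product: 13 (2S)-2-[(2E)-4-hydroxy-4-methylpent-2-en-1-yl]-5-methoxy-2-methyl-3,4-dihydro-2H-furo[3,4-h]chromen-9(7H)-one, via hydroxy selenide 11 (not isolated), via selenoxide 12 (not isolated)
Conditions: PhSeSePh, NaBH4, EtOH, rt to 60 °C; then H2O2, THF, 0 °C to rt
Reagents that add atoms: none
Why: In the Sharpless–Lauer sequence the selenolate opens the epoxide at the less hindered secondary carbon, and syn-elimination of the selenoxide away from the carbinol carbon should give the E-configured tertiary allylic alcohol.

Step 8
Reactants: 13 lactone with the tertiary allylic alcohol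
Product: 14 [(2S)-8-(hydroxymethyl)-2-[(2E)-4-hydroxy-4-methylpent-2-en-1-yl]-5-methoxy-2-methyl-3,4-dihydro-2H-chromen-7-yl]methanol
Conditions: LiAlH4, THF, 0 °C; aqueous NaOH work-up
Reagents that add atoms: none
Why: Hydride reduction of the lactone should open the temporary ring to the 1,2-bis(hydroxymethyl)arene; the isolated alkene, the aryl ethers and C2 are inert.

Step 9
Reactants: 14 triol; 15 hexadecanoyl chloride (palmitoyl chloride, 1.0 equiv)
Product: 16 [(2S)-8-(hydroxymethyl)-2-[(2E)-4-hydroxy-4-methylpent-2-en-1-yl]-5-methoxy-2-methyl-3,4-dihydro-2H-chromen-7-yl]methyl hexadecanoate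
Conditions: 2,4,6-collidine, CH2Cl2, −78 to −40 °C
Reagents that add atoms: none
Why: Site-selective O-acylation with an acyl chloride and a hindered pyridine base at low temperature should take the C7 hydroxymethyl, because the C8 hydroxymethyl sits between two ortho substituents (O1 and the C7 arm) and the tertiary alcohol does not acylate.

Step 10
Reactants: 16 monopalmitate
Product: 18 [(2S)-8-formyl-5-methoxy-2-methyl-2-(4-methyl-2-oxopent-3-en-1-yl)-3,4-dihydro-2H-chromen-7-yl]methyl hexadecanoate, via aldehyde 17 (not isolated)
Conditions: pyridinium chlorochromate [C5H5NH][CrO3Cl] (4 equiv), NaOAc, 4 Å molecular sieves, CH2Cl2, rt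
Reagents that add atoms: pyridinium chlorochromate, [O-][Cr](=O)(=O)Cl.c1cc[nH+]cc1 (supplies the ketone oxygen)
Why: The chlorochromate oxidises the benzylic alcohol to the aldehyde and effects the Babler–Dauben oxidative 1,3-transposition of the tertiary allylic alcohol ([3,3] shift of its chromate ester, then oxidation) to the β,β-dimethyl enone; the acetate buffer protects the β-aryloxy ketone.

**Compound list**

1 | 4-methoxy-2-methylbenzoic acid | Cc1cc(OC)ccc1C(=O)O | starting material
2 | 2-iodo-4-methoxy-6-methylbenzoic acid | Cc1cc(OC)cc(I)c1C(=O)O | intermediate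
3 | 2-(bromomethyl)-6-iodo-4-methoxybenzoic acid | BrCc1cc(OC)cc(I)c1C(=O)O | intermediate (not isolated)
4 | 7-iodo-5-methoxyisobenzofuran-1(3H)-one | COc1cc(I)c2C(=O)OCc2c1 | intermediate
5 | (R)-(−)-linalool, (3R)-3,7-dimethylocta-1,6-dien-3-ol | C=C[C@](C)(O)CCC=C(C)C | starting material
6 | 9-[(3S)-3-hydroxy-3,7-dimethyloct-6-en-1-yl]-9-borabicyclo[3.3.1]nonane (same geometry as 5; S by CIP ranking) | C1CCC2CCCC1B2CC[C@](C)(O)CCC=C(C)C | intermediate (not isolated)
7 | (3R)-3,7-dimethyloct-6-ene-1,3-diol | OCC[C@](C)(O)CCC=C(C)C | intermediate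
8 | (3R)-1-bromo-3,7-dimethyloct-6-en-3-ol | BrCC[C@](C)(O)CCC=C(C)C | intermediate
9 | (2R)-5-methoxy-2-methyl-2-(4-methylpent-3-en-1-yl)-3,4-dihydro-2H-furo[3,4-h]chromen-9(7H)-one (lactone C=O on chroman C8, lactone CH2 on C7) | O=C1OCc2cc(OC)c3c(c12)O[C@](C)(CCC=C(C)C)CC3 | intermediate
10 | (2S)-2-[2-(3,3-dimethyloxiran-2-yl)ethyl]-5-methoxy-2-methyl-3,4-dihydro-2H-furo[3,4-h]chromen-9(7H)-one, both oxirane epimers | O=C1OCc2cc(OC)c3c(c12)O[C@](C)(CCC4OC4(C)C)CC3 | intermediate
11 | (2S)-2-[4-hydroxy-4-methyl-3-(phenylselanyl)pentyl]-5-methoxy-2-methyl-3,4-dihydro-2H-furo[3,4-h]chromen-9(7H)-one, both epimers at the selenium-bearing carbon | O=C1OCc2cc(OC)c3c(c12)O[C@](C)(CCC([Se]c4ccccc4)C(C)(C)O)CC3 | intermediate (not isolated)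
12 | selenoxide of 11, (2S)-2-[4-hydroxy-4-methyl-3-(phenylseleninyl)pentyl] analogue | O=C1OCc2cc(OC)c3c(c12)O[C@](C)(CCC([Se](=O)c4ccccc4)C(C)(C)O)CC3 | intermediate (not isolated)
13 | (2S)-2-[(2E)-4-hydroxy-4-methylpent-2-en-1-yl]-5-methoxy-2-methyl-3,4-dihydro-2H-furo[3,4-h]chromen-9(7H)-one | O=C1OCc2cc(OC)c3c(c12)O[C@](C)(C/C=C/C(C)(C)O)CC3 | intermediate
14 | [(2S)-8-(hydroxymethyl)-2-[(2E)-4-hydroxy-4-methylpent-2-en-1-yl]-5-methoxy-2-methyl-3,4-dihydro-2H-chromen-7-yl]methanol | OCc1cc(OC)c2c(c1CO)O[C@](C)(C/C=C/C(C)(C)O)CC2 | intermediate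
15 | hexadecanoyl chloride (palmitoyl chloride) | CCCCCCCCCCCCCCCC(=O)Cl | starting material
16 | [(2S)-8-(hydroxymethyl)-2-[(2E)-4-hydroxy-4-methylpent-2-en-1-yl]-5-methoxy-2-methyl-3,4-dihydro-2H-chromen-7-yl]methyl hexadecanoate | CCCCCCCCCCCCCCCC(=O)OCc1cc(OC)c2c(c1CO)O[C@](C)(C/C=C/C(C)(C)O)CC2 | intermediate
17 | [(2S)-8-formyl-2-[(2E)-4-hydroxy-4-methylpent-2-en-1-yl]-5-methoxy-2-methyl-3,4-dihydro-2H-chromen-7-yl]methyl hexadecanoate | CCCCCCCCCCCCCCCC(=O)OCc1cc(OC)c2c(c1C=O)O[C@](C)(C/C=C/C(C)(C)O)CC2 | intermediate (not isolated)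
18 | [(2S)-8-formyl-5-methoxy-2-methyl-2-(4-methyl-2-oxopent-3-en-1-yl)-3,4-dihydro-2H-chromen-7-yl]methyl hexadecanoate | CCCCCCCCCCCCCCCC(=O)OCc1cc(OC)c2c(c1C=O)O[C@](C)(CC(=O)C=C(C)C)CC2 | target

**Step count**

Total steps: 10. Longest linear sequence: 8 steps (steps 1, 2, 5–10 from 1, or steps 3, 4, 5–10 from 5).

**Steps most likely to fail**

1. Step 5. Palladation of the C4a–H bond, which is flanked by the methoxy group, may be too slow, so that the aryl–norbornyl palladium intermediate is diverted into norbornene-containing products. The bromohydrin may also be consumed by the base (oxetane formation or fragmentation) before it alkylates. The fallback makes the two bonds one after the other by known cross-couplings on an arene that carries two different halogens. It sets out from 1 and from 5 (through its 9-BBN adduct 6) and comes back to the route at 9.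
 - Electrophilic bromination of 1 with Br2 in AcOH at rt, directed ortho to the methoxy group and para to the methyl group, should give 5-bromo-4-methoxy-2-methylbenzoic acid F1 with the bromine on the future C4a.
 - O-Methylation of F1 with MeI and K2CO3 in DMF gives methyl 5-bromo-4-methoxy-2-methylbenzoate F2 as the substrate for metalation.
 - Magnesiation of F2 at the ring C–H between the ester and the bromine with TMPMgCl·LiCl in THF at −20 °C, then a hexachloroethane quench, gives methyl 3-bromo-2-chloro-4-methoxy-6-methylbenzoate F3 with the chlorine on the future C8a. The lithium-free magnesium amide is chosen so that the ortho-bromo aryl metal does not collapse to an aryne.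
 - Wohl–Ziegler bromination of F3 with NBS and AIBN in PhCl at 85 °C gives methyl 3-bromo-6-(bromomethyl)-2-chloro-4-methoxybenzoate F4 as the benzylic bromide.
 - Hydrolytic lactonisation of F4 with CaCO3 in aqueous 1,4-dioxane at 100 °C gives 6-bromo-7-chloro-5-methoxyisobenzofuran-1(3H)-one F5 as the dihalophthalide.
 - B-alkyl Suzuki–Miyaura coupling of F5 with borane 6, using PdCl2(dppf) and K3PO4 in THF/H2O at 65 °C with an acidic work-up, joins C4 to C4a at the bromide only. It gives 7-chloro-6-[(3R)-3-hydroxy-3,7-dimethyloct-6-en-1-yl]-5-methoxyisobenzofuran-1(3H)-one F6 with the chloride intact.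
 - Intramolecular Buchwald-type etherification of the aryl chloride of F6 with its tertiary alcohol, using Pd(OAc)2, 2-(di-tert-butylphosphino)-1,1'-binaphthyl and Cs2CO3 in toluene at 90 °C, then closes O1–C8a and gives 9.

2. Step 9. The two benzylic hydroxyls may be poorly discriminated, with double acylation or acyl migration between them. The fallback removes the choice by never having both alcohols free. It sets out from 13 and comes back at 17, which is then taken through the transposition of step 10.
 - Lactone 13 is opened with Me2AlNMe2, made from AlMe3 and Me2NH·HCl in CH2Cl2 at rt. This gives (2S)-7-(hydroxymethyl)-2-[(2E)-4-hydroxy-4-methylpent-2-en-1-yl]-5-methoxy-N,N,2-trimethyl-3,4-dihydro-2H-chromene-8-carboxamide F7 as a hydroxy amide with a single primary hydroxyl.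
 - Acylation of F7 with 15, using pyridine and DMAP in CH2Cl2 at 0 °C directly after isolation, gives [(2S)-8-(dimethylcarbamoyl)-2-[(2E)-4-hydroxy-4-methylpent-2-en-1-yl]-5-methoxy-2-methyl-3,4-dihydro-2H-chromen-7-yl]methyl hexadecanoate F8 with the amide untouched.
 - Reduction of the tertiary amide of F8 with Cp2Zr(H)Cl in THF at rt, which spares the ester, then gives aldehyde 17.

3. Step 10. The acidic chromium reagent may ionise the tertiary allylic alcohol (dehydration to a diene) or promote loss of the aryloxy group β to the new ketone. The fallback separates the two oxidations and replaces the oxidative rearrangement by isomerisation followed by a neutral oxidation. It sets out from 16 and comes back at 18.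
 - The benzylic alcohol alone is oxidised with MnO2 in CH2Cl2 at rt to isolated 17.
 - Catalytic Ph3SiOReO3 in Et2O at 0 °C shifts the hydroxyl 1,3 and gives [(2S)-8-formyl-2-(2-hydroxy-4-methylpent-3-en-1-yl)-5-methoxy-2-methyl-3,4-dihydro-2H-chromen-7-yl]methyl hexadecanoate F9 as either carbinol epimer.
 - Dess–Martin periodinane with NaHCO3 in CH2Cl2 at rt then oxidises F9 to 18.

**Further compounds**

F1 | step 5 | 5-bromo-4-methoxy-2-methylbenzoic acid | Cc1cc(OC)c(Br)cc1C(=O)O
F2 | step 5 | methyl 5-bromo-4-methoxy-2-methylbenzoate | Cc1cc(OC)c(Br)cc1C(=O)OC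
F3 | step 5 | methyl 3-bromo-2-chloro-4-methoxy-6-methylbenzoate | Cc1cc(OC)c(Br)c(Cl)c1C(=O)OC
F4 | step 5 | methyl 3-bromo-6-(bromomethyl)-2-chloro-4-methoxybenzoate | BrCc1cc(OC)c(Br)c(Cl)c1C(=O)OC
F5 | step 5 | 6-bromo-7-chloro-5-methoxyisobenzofuran-1(3H)-one | COc1cc2COC(=O)c2c(Cl)c1Br
F6 | step 5 | 7-chloro-6-[(3R)-3-hydroxy-3,7-dimethyloct-6-en-1-yl]-5-methoxyisobenzofuran-1(3H)-one | COc1cc2COC(=O)c2c(Cl)c1CC[C@](C)(O)CCC=C(C)C
F7 | step 9 | (2S)-7-(hydroxymethyl)-2-[(2E)-4-hydroxy-4-methylpent-2-en-1-yl]-5-methoxy-N,N,2-trimethyl-3,4-dihydro-2H-chromene-8-carboxamide | OCc1cc(OC)c2c(c1C(=O)N(C)C)O[C@](C)(C/C=C/C(C)(C)O)CC2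
F8 | step 9 | [(2S)-8-(dimethylcarbamoyl)-2-[(2E)-4-hydroxy-4-methylpent-2-en-1-yl]-5-methoxy-2-methyl-3,4-dihydro-2H-chromen-7-yl]methyl hexadecanoate | CCCCCCCCCCCCCCCC(=O)OCc1cc(OC)c2c(c1C(=O)N(C)C)O[C@](C)(C/C=C/C(C)(C)O)CC2
F9 | step 10 | [(2S)-8-formyl-2-(2-hydroxy-4-methylpent-3-en-1-yl)-5-methoxy-2-methyl-3,4-dihydro-2H-chromen-7-yl]methyl hexadecanoate | CCCCCCCCCCCCCCCC(=O)OCc1cc(OC)c2c(c1C=O)O[C@](C)(CC(O)C=C(C)C)CC2
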